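The data were computed on assumed constants; scatter was added.

At 40.0 h, the last reading of the theta run, the starting material had stopped moving, and I had to say what a flask with less third reagent held after 15 d.

common to all: starting material 0.086 M; partner 0.0688 M; gas 5.6 mM (held)
- theta: third reagent 0.22 M; run made earlier
- flask: third reagent 0.112 M; time 15 d

theta run (percent of the starting material charged)

| time / h | starting material / % | target / % |
|---|---|---|
| 5.00 | 78.0 | 0.9 |
| 12.0 | 72.2 | 3.1 |
| 25.0 | 69.3 | 8.0 |
| 40.0 | 68.9 | 9.4 |

(standard deviation of a reading: 0.5 percentage points)

- at the start none of the gas is in solution

1. how much of the starting material has reacted by 15 d
2. how much target there is at 15 d, in percent of the starting material charged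

Between the last two readings the starting material fell 0.4 percentage points, less than the scatter of 0.5 points, so I read the theta run as stalled with 31.1% lost. My rule of thumb put a stall where the limiting reagent ends. Here that was the partner, the smaller charge, and at one partner to one starting material the rule allowed 80.0%. The theta run stopped far short of that.

The lost starting material per partner charged came to 0.389, and I called this the partner efficiency. At one the rule held; below one it broke. If the partner had stopped the run, some of it had gone elsewhere, and such a loss can shift with the charges, so I treated the figure as a reading for this pair of charges.

The flask had the theta charges of both, so I carried the reading over and reckoned 31.1% lost. I kept the third reagent, cut to half, out of this, because at 5.00 h the theta run had lost 22.0% of its starting material with 0.9% target standing.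

The forecast gave 30% reacted and 10% target, also on “a nearly unchanged plateau”, but it pointed to a dying catalyst or active species where I took the partner to have stopped the run.

The flask gave 31.9% reacted and 11.0% target, with 0% of the partner left at 15.0 d.

    2 partner → self-condensation product (k = 0.0714 /M/min)
    second reagent + intermediate A → intermediate B (k = 0.0746 /M/min)
    third reagent + intermediate B → target (k = 0.0324 /M/min)
    gas ⇌ second reagent, rate k4*(csat - [second reagent]) (kL = 0.0279 /min)
    intermediate A → decomposed reagent (k = 7.69 × 10⁻⁴ /min)
    starting material + partner → intermediate A (k = 0.0321 /M/min)

At the start of the flask, the partner went to intermediate A at 0.28 of the rate at which it went to self-condensation product. By 0.0984 d that ratio had reached 0.73, still below one. The partner efficiency of the flask came to 0.399, and in the neighbouring flask with 0.017 M of partner, where 14.0% reacted, it came to 0.708.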